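Locants C1–C10 are those of the ring atoms in the order of the target SMILES; ring A is C1, C2, C3, C9, C10 and ring B is C3–C9. "β" is the face of the bicycle that carries the C3 methyl group and H-9, "α" the opposite face.

## Analysis of the target

The target (34) is a cis-fused bicyclo[5.3.0]decane of the daucane type, with cyclopentane ring A sharing the C3–C9 bond with cycloheptene ring B. It has six stereocentres, (1S,3S,4S,8S,9R,10R) in the locants used here. The C3 methyl group, H-9, the tertiary C10 hydroxyl, the C1 acetoxy group and the C4 hydroxyl lie on the β face. The C8 aroyloxy group and the C10 isopropyl group lie on the α face, the face on which ring A is folded under ring B. Four oxygens in three different states (secondary acetate at C1, free secondary alcohol at C4, allylic 4-hydroxybenzoate at C8, free tertiary alcohol at C10) and a free phenol must be told apart; the acetate can migrate to the neighbouring hydroxyl under base and the allylic aryl ester is sensitive to acid and to alkoxides. The hard part is the run of three congested centres C3–C9–C10 (quaternary C3 at the fusion, fully substituted C10 carbinol) on a seven-membered ring with little conformational bias. C6 is not stereogenic in the target, so an sp3 C6 bearing methyl can serve as a temporary stereocentre and be turned into the C6=C7 alkene late through a C8 ketone, which also lets hydride addition set C8. The route rests on ring A: its C1/C10 cis-diol is the osmylation product of a C1=C10 cyclopentene with isopropyl on C10, and in that cyclopentene the C2–C3 bond ends at the quaternary carbon, which is the bond a 1,3-shift makes from a vinylcyclopropane (C3–C9–C10, vinyl C1=C2 on C10) fused to ring B across C3–C9.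

## Retrosynthetic reasoning

**Ester and silyl groups (34 ⇐ 33 ⇐ 29 + 32).** The last bond made is the C8–O acyl bond. The aroyl group is brought in as the silyl-protected acid 32 (from 30), so that the phenol, the C4 hydroxyl and the C10 hydroxyl are all released from 33 in one fluoride step that leaves both esters alone.

**C6=C7 alkene and C8 carbinol (29 ⇐ 28 ⇐ 27 ⇐ 26).** The allylic alcohol 29 is the 1,2-reduction product of enone 28, and 28 is the dehydrogenation product of ketone 26 through enol ether 27. Cutting here removes the C6 stereocentre of the precursors and re-creates C8 by hydride attack on the convex β face, which gives the 8α-oxygen.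

**C1 and C10 oxygens (26 ⇐ 25 ⇐ 24 ⇐ 23 ⇐ 22).** Both ring-A oxygens come from one syn-dihydroxylation of the C1=C10 alkene of 22, and the secondary C1 hydroxyl of 23 is acetylated at once. This is placed before C8 is oxidised on purpose. A C8 ketone beside an intact C1=C10 alkene would be β,γ-unsaturated, with a doubly activated H-9, and enolisation for the dehydrogenation would then threaten the ring fusion. After osmylation C9 lies between two fully substituted carbons, so enolisation can only go towards C7.

**Ring A (22 ⇐ 21), the key disconnection.** The C2–C3 bond is cut and C10 is reconnected to C3, which gives vinylcyclopropane 21. Forward, a nickel-catalysed 1,3-shift must break C3–C10, not C9–C10, and join C2 to C3 on the face that C10 leaves. This closes the cis-fused ring A and creates the quaternary centre at the expense of cyclopropane strain.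

**Vinyl and isopropyl groups (21 ⇐ 20 ⇐ 19 ⇐ 18 ⇐ 17 ⇐ 16).** The vinyl group is cut at C1=C2 back to lactol 19 and lactone 18. Because C1 is tied to O8 in the lactone, the vinyl group is necessarily endo and the C8 oxygen is released in the same operation for protection as 21. The isopropyl group is cut back to the exo acetyl group of 16 (methylenation to 17, then hydrogenation). It must be finished before the vinyl group exists.

**Cyclopropane (16 ⇐ 15 ⇐ 12 + 13).** The C9–C10 and C3–C10 bonds are cut together. Forward, a metal carbene generated from diazo ester 15 adds to the C3=C9 alkene of the cycloheptenol ester. The tether through O8 forces the addition onto the α face and fixes which carbonyl is endo. The acetoacetyl unit comes from 13.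

**Ring B (12 ⇐ 11 ⇐ 10).** The C8 carbinol is traced to enone 11 (reagent-controlled reduction). The C3=C9 alkene of 11 is cut by ring-closing metathesis to the acyclic dienone 10.

**Chain (10 ⇐ 8 ⇐ 7 ⇐ 6 ⇐ 5 ⇐ 3, with 4 and 9).** The C8–C9 and C3–C4 bonds are cut at two acyl substitutions, with vinyl reagent 9 on amide 8 and isopropenyl reagent 4 on amide 3. The C4 carbinol is set between them by a reagent-controlled ketone reduction and silylated.

**Absolute configuration (3 ⇐ 2 ⇐ 1).** The two ends of the glutarate are distinguished by opening the prochiral anhydride 1 enantioselectively to the half-ester 2. The resulting C6 centre keeps every intermediate a single diastereomer until it is erased in 28.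

## Alternatives that were turned down

**Alternative 1: type 2 carbonyl-ene closure of ring B.**
- Disconnection: C4–C5. The substrate is formyl cyclopentane A1, which already holds ring A with the C1/C10 diol as an acetonide, the quaternary C3 bearing the aldehyde, and a methallyl ketone side chain on C9.
- Key step: an aluminium Lewis acid activates the neopentyl aldehyde, the terminal methylene C5 attacks it and a methyl hydrogen is passed on. This gives hydroxy ketone A2 with the C4 hydroxyl and an exocyclic methylene on C6.
- For: the C4 carbinol is made in the ring-forming step. The exocyclic alkene needs only to migrate into conjugation with the C8 ketone to give the enone, so no dehydrogenation is needed. On this point it is stronger than the chosen route.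
- Against: ene closures are dependable for six-membered rings and much less so for seven. The ene donor in A1 is a β,γ-unsaturated ketone whose C7 hydrogens are doubly activated, so the Lewis acid can isomerise it into conjugation or be held by the ketone. H-9 is epimerisable. The C4 configuration would come from a medium-ring transition state with no clear bias. A1 itself, a cyclopentane with three contiguous congested centres, is as hard to make as the target's ring A.
- Comparison: the chosen route sets C3, C9 and C10 from a tether-controlled cyclopropane and adds the ring-A oxygens in one osmylation, at the price of a longer C6–C8 end game.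

**Alternative 2: decalin to hydroazulene by pinacol-type ring contraction.**
- Disconnection: C3–C9, traced back to the C3–C8 bond of the trans-decalin hydroxy mesylate A3.
- Key step: a strong alkoxide base deprotonates the tertiary C8 hydroxyl, and the ring bond C3–C8, antiperiplanar to the equatorial sulfonate, shifts to C9 with inversion. This gives the cis-fused hydroazulen-8-one A4.
- For: the shift is concerted and stereospecific, so its outcome is read from the decalin chair. That is more predictable than a metal insertion that must choose between two cyclopropane bonds. Angular-methyl decalins are reached by well-worn annulation chemistry, and the C8 ketone arrives where the enone is needed.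
- Against: A4 has neither the isopropyl group nor the C1 oxygen. C10 arrives as a protected secondary alcohol and must be oxidised, given an isopropyl nucleophile on a hindered enolisable cyclopentanone with facial control, and C1 must be oxygenated separately. When C8 and C10 are both carbonyls, C9 is a 1,3-dicarbonyl methine open to epimerisation and retro-Claisen cleavage. A3 needs six defined stereocentres on the decalin.
- Comparison: the key step is more reliable than in the chosen route, but the chosen route carries the isopropyl group through the key step and needs no new C–C bond on ring A afterwards.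

**Alternative 3: tethered oxyallyl (4+3) cycloaddition.**
- Disconnection: C3–C9 and C5–C6 together. The substrate is chloro ketone A5, an acetonide holding C1 and C10, with the chloro ketone chain on C1 and a 2-silyloxy diene on C10.
- Key step: base-induced ionisation to the oxyallyl cation and addition across the diene termini. This gives A6 with both rings, the quaternary C3, a C4 ketone and a C7=C8 silyl enol ether.
- For: it is the most convergent plan. The enol ether in A6 is already the regiodefined one needed for dehydrogenation to the C6=C7 enone, so the regiochemical question of steps 22–23 does not arise. On step economy it is clearly ahead.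
- Against: the fully substituted oxyallyl terminus must bond to a diene terminus attached to a quaternary oxygenated carbon. Four diastereomeric outcomes are possible (fusion geometry and face relative to the acetonide), with only the tether to bias them. The silyloxy diene can react stepwise (simple alkylation or five-ring formation) or be solvolysed, and the chloro ketone can undergo Favorskii chemistry. The C4 ketone must then be reduced next to the quaternary centre with the right facial sense.
- Comparison: the chosen route is longer, but each stereocentre is set by a separate event with a nameable control element (tether, reagent, convex face).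

Key step: step 17

Assumption: the quinine-derived catalyst (DHQ)2AQN is taken to open anhydride 1 to the R half-ester 2; if its sense is the opposite, the quinidine-derived pseudoenantiomer (DHQD)2AQN is used under the same conditions.

## Route

Step 1
Reactants: 1 3-methylglutaric anhydride
Product: 2 (3R)-5-methoxy-3-methyl-5-oxopentanoic acid
Conditions: MeOH (10 equiv), (DHQ)2AQN (0.3 equiv), Et2O, −40 °C
Reagents that add atoms: methanol, CO
Why: Alkaloid general-base catalysis distinguishes the enantiotopic carbonyl groups of the prochiral anhydride (desymmetrising alcoholysis); the C6 centre set here is temporary, and any enantiomeric leak should be removed later as a diastereomer after the two reagent-controlled reductions.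

Step 2
Reactants: 2 (3R)-5-methoxy-3-methyl-5-oxopentanoic acid
Product: 3 methyl (3R)-5-[methoxy(methyl)amino]-3-methyl-5-oxopentanoate
Conditions: MeNHOMe·HCl, EDC·HCl, N-methylmorpholine, CH2Cl2, 0 °C → rt
Reagents that add atoms: N,O-dimethylhydroxylamine hydrochloride, CNOC.Cl
Why: Carbodiimide amidation of the free acid gives the Weinreb amide, which makes the acid terminus the more reactive acyl group for the first ketone synthesis.

Step 3
Reactants: 3 methyl (3R)-5-[methoxy(methyl)amino]-3-methyl-5-oxopentanoate; 4 isopropenylmagnesium bromide
Product: 5 methyl (3R)-3,6-dimethyl-5-oxohept-6-enoate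
Conditions: 4 (1.2 equiv), THF, −78 → −20 °C; cold aq. NH4Cl
Reagents that add atoms: none
Why: Grignard addition to the Weinreb amide stops at the chelated tetrahedral intermediate and is faster than attack on the methyl ester at low temperature; it brings in C3 with its methyl group and the methylene that is lost later in metathesis.

Step 4
Reactants: 5 methyl (3R)-3,6-dimethyl-5-oxohept-6-enoate
Product: 6 methyl (3R,5S)-5-hydroxy-3,6-dimethylhept-6-enoate
Conditions: (R)-2-methyl-CBS-oxazaborolidine (0.2 equiv), catecholborane, toluene, −78 °C
Reagents that add atoms: none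
Why: Corey–Bakshi–Shibata reduction in which the isopropenyl group is the large substituent, so the R catalyst should give the S carbinol (C4 of the target); catecholborane avoids hydroboration of the alkene, and the hydroxy ester is silylated at once to forestall lactonisation.

Step 5
Reactants: 6 methyl (3R,5S)-5-hydroxy-3,6-dimethylhept-6-enoate
Product: 7 methyl (3R,5S)-5-[(tert-butyldimethylsilyl)oxy]-3,6-dimethylhept-6-enoate
Conditions: TBSCl, imidazole, DMF, rt
Reagents that add atoms: tert-butyldimethylsilyl chloride, CC(C)(C)[Si](C)(C)Cl
Why: Standard silylation of a secondary allylic alcohol; the TBS ether is chosen because it has to survive bases, hydrides, oxidants and Lewis acids until the last step.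

Step 6
Reactants: 7 methyl (3R,5S)-5-[(tert-butyldimethylsilyl)oxy]-3,6-dimethylhept-6-enoate
Product: 8 (3R,5S)-5-[(tert-butyldimethylsilyl)oxy]-N-methoxy-N,3,6-trimethylhept-6-enamide
Conditions: MeNHOMe·HCl, iPrMgCl, THF, −20 → 0 °C
Reagents that add atoms: N,O-dimethylhydroxylamine hydrochloride, CNOC.Cl
Why: The magnesium amide formed in the flask converts the methyl ester directly into the Weinreb amide (ester aminolysis), preparing the second mono-addition.

Step 7
Reactants: 8 (3R,5S)-5-[(tert-butyldimethylsilyl)oxy]-N-methoxy-N,3,6-trimethylhept-6-enamide; 9 vinylmagnesium bromide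
Product: 10 (5R,7S)-7-[(tert-butyldimethylsilyl)oxy]-5,8-dimethylnona-1,8-dien-3-one
Conditions: 9 (1.5 equiv), THF, −78 → 0 °C; inverse quench into cold 1 M HCl
Reagents that add atoms: none
Why: Weinreb ketone synthesis gives the vinyl ketone; the cold acidic quench keeps the liberated hydroxylamine protonated so that it does not add to the enone.

Step 8
Reactants: 10 (5R,7S)-7-[(tert-butyldimethylsilyl)oxy]-5,8-dimethylnona-1,8-dien-3-one
Product: 11 (4S,6R)-4-[(tert-butyldimethylsilyl)oxy]-3,6-dimethylcyclohept-2-en-1-one
Conditions: second-generation Hoveyda–Grubbs catalyst (5–10 mol%), toluene (5 mM), 80 °C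
Reagents that add atoms: none
Why: Ring-closing metathesis between a vinyl ketone and a 1,1-disubstituted alkene forms the trisubstituted C3=C9 enone with loss of ethylene; high dilution and a phosphine-free catalyst are used because neither alkene initiates readily.

Step 9
Reactants: 11 (4S,6R)-4-[(tert-butyldimethylsilyl)oxy]-3,6-dimethylcyclohept-2-en-1-one
Product: 12 (1S,4S,6S)-4-[(tert-butyldimethylsilyl)oxy]-3,6-dimethylcyclohept-2-en-1-ol (C6 unchanged in space; its descriptor changes with the priorities)
Conditions: (R)-2-methyl-CBS-oxazaborolidine (0.2 equiv), catecholborane, toluene, −78 → −40 °C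
Reagents that add atoms: none
Why: Corey–Bakshi–Shibata 1,2-reduction of the enone with the alkenyl side as the large group; the R catalyst should give the 1S alcohol, i.e. the C8 hydroxyl trans to the C4 silyloxy and C6 methyl groups, on the face to which the cyclopropane will be delivered.

Step 10
Reactants: 12 (1S,4S,6S)-4-[(tert-butyldimethylsilyl)oxy]-3,6-dimethylcyclohept-2-en-1-ol; 13 2,2,6-trimethyl-4H-1,3-dioxin-4-one
Product: 15 (1S,4S,6S)-4-[(tert-butyldimethylsilyl)oxy]-3,6-dimethylcyclohept-2-en-1-yl 2-diazo-3-oxobutanoate, via acetoacetate 14 (not isolated)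
Conditions: 13 (1.5 equiv), toluene, 110 °C (acetone distilled off); then MeCN, Et3N, 4-acetamidobenzenesulfonyl azide, 0 °C → rt
Reagents that add atoms: 4-acetamidobenzenesulfonyl azide, CC(=O)Nc1ccc(cc1)S(=O)(=O)N=[N+]=[N-]
Why: Thermolysis of the dioxinone releases acetylketene, which acylates the alcohol cleanly; the resulting 1,3-dicarbonyl methylene then undergoes Regitz diazo transfer under mild base.

Step 11
Reactants: 15 (1S,4S,6S)-4-[(tert-butyldimethylsilyl)oxy]-3,6-dimethylcyclohept-2-en-1-yl 2-diazo-3-oxobutanoate
Product: 16 acetyl lactone: tricyclic γ-lactone with the cyclopropane C3–C9–C10 on the α face of ring B, lactone O8–C1(=O)–C10 (carbonyl endo), exo acetyl on C10, 3β-methyl, 4β-OTBS, 6β-methyl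
Conditions: Rh2(OAc)4 (2 mol%), CH2Cl2, 40 °C, slow addition of 15
Reagents that add atoms: none
Why: Intramolecular cyclopropanation of an allylic diazoacetoacetate by the dirhodium carbenoid; the ester tether allows addition only to the face of the C8 oxygen, which sets C3, C9 and C10 together and places the ester carbonyl endo and the acetyl group exo.

Step 12
Reactants: 16 acetyl lactone
Product: 17 isopropenyl lactone (as 16, exo isopropenyl on C10)
Conditions: Ph3PCH3Br, KOtBu, toluene, 0 → 70 °C
Reagents that add atoms: methyltriphenylphosphonium bromide, C[P+](c1ccccc1)(c1ccccc1)c1ccccc1.[Br-]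
Why: Wittig methylenation is selective for the ketone over the lactone carbonyl; C10 is quaternary, so no stereocentre can be lost.

Step 13
Reactants: 17 isopropenyl lactone
Product: 18 isopropyl lactone (as 16, exo isopropyl on C10)
Conditions: H2 (1 atm), [Ir(cod)(PCy3)(py)]PF6 (5 mol%), CH2Cl2, rt
Reagents that add atoms: none
Why: Homogeneous iridium hydrogenation reduces hindered 1,1-disubstituted alkenes, can be directed by the lactone carbonyl, and does not hydrogenolyse the cyclopropane as a heterogeneous palladium catalyst might.

Step 14
Reactants: 18 isopropyl lactone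
Product: 19 lactol (as 18 with C1 as hemiacetal, both anomers)
Conditions: iBu2AlH, CH2Cl2, −78 °C; aq. potassium sodium tartrate
Reagents that add atoms: none
Why: Half-reduction of a γ-lactone stops at the stable aluminium hemiacetal at low temperature.

Step 15
Reactants: 19 lactol
Product: 20 cyclopropyl carbinol: 8α-hydroxy-10-isopropyl-10-(endo-vinyl)-3β,6β-dimethyl-4β-[(tert-butyldimethylsilyl)oxy]bicyclo[5.1.0]octane (target locants)
Conditions: Ph3PCH3Br, KOtBu, THF, 0 → 50 °C
Reagents that add atoms: methyltriphenylphosphonium bromide, C[P+](c1ccccc1)(c1ccccc1)c1ccccc1.[Br-]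
Why: The lactol is in equilibrium with the non-enolisable cyclopropanecarbaldehyde, which is methylenated (Wittig reaction on a cyclopropane-fused lactol); the vinyl group is endo because C1 was tied to O8, and the C8 hydroxyl is released.

Step 16
Reactants: 20 cyclopropyl carbinol
Product: 21 4-methoxybenzyl ether of 20 (C8 α-OPMB; substrate of the rearrangement)
Conditions: NaH, 4-methoxybenzyl chloride, Bu4NI (cat.), DMF, 0 °C → rt
Reagents that add atoms: 4-methoxybenzyl chloride, COc1ccc(CCl)cc1
Why: Williamson etherification under basic conditions, chosen because the cyclopropylcarbinyl alcohol would ionise under acidic benzylation; PMB can later be removed oxidatively beside the C4 silyl ether.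

Step 17
Reactants: 21 4-methoxybenzyl ether (endo-vinyl cyclopropane)
Product: 22 cis-fused cyclopentene: 10-isopropyl-Δ1(10)-hydroazulene with 3β-methyl, 9β-H, 4β-OTBS, 6β-methyl, 8α-OPMB
Conditions: Ni(cod)2 (10 mol%), 1,3-bis(2,6-diisopropylphenyl)imidazol-2-ylidene (20 mol%), toluene, 25 → 40 °C
Reagents that add atoms: none
Why: The zerovalent nickel–carbene fragment binds the endo vinyl group and inserts into the allylic cyclopropane bond C3–C10; the nickel allyl then shifts its point of attachment from C10 to C2, and the resulting six-membered nickelacycle (Ni, C2, C1, C10, C9, C3) reductively eliminates the C2–C3 bond. The closest known reaction type is the zerovalent nickel/N-heterocyclic carbene vinylcyclopropane–cyclopentene rearrangement of unactivated, including ring-fused, vinylcyclopropanes at ambient temperature. Ring A is closed by this reductive elimination, a net suprafacial 1,3-shift of C3 from C10 to C2, and it only requires C2 to sit cis to C9 on the allyl, which π–σ–π equilibration of the nickel allyl allows. The quaternary centre C3 is formed with retention: nickel replaces C10 on the α face and hands C3 to C2 on the same face, so ring A stays cis-fused and the C3 methyl group stays β. The step needs cleavage of C3–C10 and not C9–C10; C3–C10 joins two fully substituted carbons and is the longest and most strained ring bond, and the C8 PMB ether lies on the cyclopropane face and shields the C9 flank of the endo vinyl group while the C4 silyl ether points to the other face. Working at 25–40 °C keeps the substrate well below the temperature at which the endo vinyl group would take H-4 or H-8 in a homodienyl 1,5-hydrogen shift. The PMB and TBS ethers are inert to the catalyst at this temperature.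

Step 18
Reactants: 22 cis-fused cyclopentene
Product: 23 1β,10β-diol (10α-isopropyl; 4β-OTBS, 8α-OPMB)
Conditions: OsO4 (5 mol%), N-methylmorpholine N-oxide, acetone/H2O (4:1), rt; aq. Na2SO3
Reagents that add atoms: osmium tetroxide, O=[Os](=O)(=O)=O; N-methylmorpholine N-oxide, C[N+]1([O-])CCOCC1
Why: Catalytic syn-dihydroxylation of the only alkene; osmium should add to the convex β face (that of H-9), since the α face is covered by ring B and the α-oriented C8 ether, giving the cis-diol with both oxygens β.

Step 19
Reactants: 23 1β,10β-diol
Product: 24 1β-acetate (10β-OH free)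
Conditions: Ac2O, pyridine, DMAP (cat.), CH2Cl2, rt
Reagents that add atoms: acetic anhydride, CC(=O)OC(C)=O
Why: Nucleophile-catalysed acylation takes the secondary C1 hydroxyl; the tertiary C10 hydroxyl is too hindered to react under these conditions.

Step 20
Reactants: 24 1β-acetate
Product: 25 8α-alcohol (1β-OAc, 10β-OH, 4β-OTBS)
Conditions: DDQ, CH2Cl2/aq. NaH2PO4–Na2HPO4 buffer (pH 7), 0 °C → rt
Reagents that add atoms: none
Why: Oxidative cleavage of the electron-rich benzyl ether through its oxocarbenium ion, which water hydrolyses; no alkene is left in the molecule, and the silyl ether and acetate are untouched.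

Step 21
Reactants: 25 8α-alcohol
Product: 26 8-ketone (1β-OAc, 10β-OH, 4β-OTBS, 6β-methyl)
Conditions: Dess–Martin periodinane, NaHCO3, CH2Cl2, rt
Reagents that add atoms: none
Why: Buffered hypervalent-iodine oxidation of a secondary alcohol under non-basic conditions, so the β-hydroxy ketone neither retro-aldolises nor epimerises at C9.

Step 22
Reactants: 26 8-ketone
Product: 27 bis-silyl compound: 10β-OTMS and 8-(trimethylsilyloxy)-Δ7 enol ether
Conditions: TMSOTf (3 equiv), Et3N (5 equiv), CH2Cl2, −78 → 0 °C
Reagents that add atoms: trimethylsilyl trifluoromethanesulfonate, C[Si](C)(C)OS(=O)(=O)C(F)(F)F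
Why: Soft enolisation silylates the tertiary hydroxyl and converts the ketone into its silyl enol ether without a strong base that would enolise the acetate; H-9 lies between two fully substituted carbons and an enol ether towards C9 would be severely strained, so enolisation should go to C7.

Step 23
Reactants: 27 bis-silyl compound
Product: 28 Δ6-8-enone (10β-OTMS, 1β-OAc, 4β-OTBS)
Conditions: Pd(OAc)2 (1.2 equiv), MeCN, rt → 40 °C
Reagents that add atoms: none
Why: Saegusa–Ito oxidation: divalent palladium forms the C7 palladium enolate, and β-hydride elimination can only take H-6, giving the C6=C7 enone and zerovalent palladium; the temporary C6 stereocentre is removed here.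

Step 24
Reactants: 28 Δ6-8-enone
Product: 29 8α-allylic alcohol (10β-OTMS, 1β-OAc, 4β-OTBS)
Conditions: NaBH4, CeCl3·7H2O, MeOH/THF, −78 °C
Reagents that add atoms: none
Why: Luche 1,2-reduction of the enone; hydride should come from the convex β face, anti to the C9–C10 bond, placing the hydroxyl α as in the target; partial loss of the tertiary TMS ether here would be harmless because that hydroxyl is not acylated in step 26 and is freed in step 27 anyway.

Step 25
Reactants: 30 4-hydroxybenzoic acid
Product: 32 4-[(tert-butyldimethylsilyl)oxy]benzoic acid, via silyl ester 31 (not isolated)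
Conditions: TBSCl (2.5 equiv), imidazole, DMF, rt; then AcOH/THF/H2O, rt
Reagents that add atoms: tert-butyldimethylsilyl chloride, CC(C)(C)[Si](C)(C)Cl
Why: Double silylation followed by selective hydrolysis of the far more labile silyl ester leaves the aryl silyl ether in place.

Step 26
Reactants: 29 8α-allylic alcohol; 32 4-[(tert-butyldimethylsilyl)oxy]benzoic acid
Product: 33 protected ester: 8α-[4-(tert-butyldimethylsilyloxy)benzoyloxy], 1β-OAc, 4β-OTBS, 10β-OTMS
Conditions: EDC·HCl, DMAP, CH2Cl2, rt
Reagents that add atoms: none
Why: Steglich esterification of the only free hydroxyl; the configuration at C8 is retained because the C–O bond is not touched.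

Step 27
Reactants: 33 protected ester
Product: 34 CNP0146780.2, (1S,3S,4S,8S,9R,10R)-1-acetoxy-4,10-dihydroxy-10-isopropyl-3,6-dimethylbicyclo[5.3.0]dec-6-en-8-yl 4-hydroxybenzoate (route locants)
Conditions: HF·pyridine, pyridine, THF, 0 °C → rt
Reagents that add atoms: none
Why: Buffered fluoride cleaves the aryl silyl ether, the tertiary TMS ether and, more slowly, the neopentyl C4 TBS ether, while the acetate and the allylic aryl ester should survive these weakly acidic, non-nucleophilic conditions.

## Compound list

1 | 3-methylglutaric anhydride | CC1CC(=O)OC(=O)C1 | starting material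
2 | (3R)-5-methoxy-3-methyl-5-oxopentanoic acid | COC(=O)C[C@H](C)CC(=O)O | intermediate
3 | methyl (3R)-5-[methoxy(methyl)amino]-3-methyl-5-oxopentanoate | COC(=O)C[C@H](C)CC(=O)N(C)OC | intermediate
4 | isopropenylmagnesium bromide | CC(=C)[Mg]Br | starting material
5 | methyl (3R)-3,6-dimethyl-5-oxohept-6-enoate | COC(=O)C[C@H](C)CC(=O)C(C)=C | intermediate
6 | methyl (3R,5S)-5-hydroxy-3,6-dimethylhept-6-enoate | C=C(C)[C@@H](O)C[C@@H](C)CC(=O)OC | intermediate
7 | methyl (3R,5S)-5-[(tert-butyldimethylsilyl)oxy]-3,6-dimethylhept-6-enoate | C=C(C)[C@@H](O[Si](C)(C)C(C)(C)C)C[C@@H](C)CC(=O)OC | intermediate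
8 | (3R,5S)-5-[(tert-butyldimethylsilyl)oxy]-N-methoxy-N,3,6-trimethylhept-6-enamide | C=C(C)[C@@H](O[Si](C)(C)C(C)(C)C)C[C@@H](C)CC(=O)N(C)OC | intermediate
9 | vinylmagnesium bromide | C=C[Mg]Br | starting material
10 | (5R,7S)-7-[(tert-butyldimethylsilyl)oxy]-5,8-dimethylnona-1,8-dien-3-one | C=C(C)[C@@H](O[Si](C)(C)C(C)(C)C)C[C@@H](C)CC(=O)C=C | intermediate
11 | (4S,6R)-4-[(tert-butyldimethylsilyl)oxy]-3,6-dimethylcyclohept-2-en-1-one | O=C1C=C(C)[C@@H](O[Si](C)(C)C(C)(C)C)C[C@@H](C)C1 | intermediate
12 | (1S,4S,6S)-4-[(tert-butyldimethylsilyl)oxy]-3,6-dimethylcyclohept-2-en-1-ol | O[C@@H]1C=C(C)[C@@H](O[Si](C)(C)C(C)(C)C)C[C@@H](C)C1 | intermediate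
13 | 2,2,6-trimethyl-4H-1,3-dioxin-4-one | CC1=CC(=O)OC(C)(C)O1 | starting material
14 | (1S,4S,6S)-4-[(tert-butyldimethylsilyl)oxy]-3,6-dimethylcyclohept-2-en-1-yl 3-oxobutanoate | CC(=O)CC(=O)O[C@@H]1C=C(C)[C@@H](O[Si](C)(C)C(C)(C)C)C[C@@H](C)C1 | intermediate (not isolated)
15 | (1S,4S,6S)-4-[(tert-butyldimethylsilyl)oxy]-3,6-dimethylcyclohept-2-en-1-yl 2-diazo-3-oxobutanoate | CC(=O)C(=[N+]=[N-])C(=O)O[C@@H]1C=C(C)[C@@H](O[Si](C)(C)C(C)(C)C)C[C@@H](C)C1 | intermediate
16 | acetyl lactone (α-cyclopropane C3–C9–C10, lactone O8–C1(=O)–C10 endo, exo acetyl on C10) | CC(=O)[C@@]12C(=O)O[C@H]3C[C@H](C)C[C@H](O[Si](C)(C)C(C)(C)C)[C@]1(C)[C@@H]23 | intermediate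
17 | isopropenyl lactone (as 16, exo isopropenyl) | C=C(C)[C@@]12C(=O)O[C@H]3C[C@H](C)C[C@H](O[Si](C)(C)C(C)(C)C)[C@]1(C)[C@@H]23 | intermediate
18 | isopropyl lactone (as 16, exo isopropyl) | CC(C)[C@@]12C(=O)O[C@H]3C[C@H](C)C[C@H](O[Si](C)(C)C(C)(C)C)[C@]1(C)[C@@H]23 | intermediate
19 | lactol (as 18, C1 hemiacetal, both anomers) | CC(C)[C@@]12C(O)O[C@H]3C[C@H](C)C[C@H](O[Si](C)(C)C(C)(C)C)[C@]1(C)[C@@H]23 | intermediate
20 | cyclopropyl carbinol (8α-OH, endo vinyl and exo isopropyl on C10) | C=C[C@]1(C(C)C)[C@]2(C)[C@@H](O[Si](C)(C)C(C)(C)C)C[C@@H](C)C[C@H](O)[C@H]12 | intermediate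
21 | 4-methoxybenzyl ether of 20 (rearrangement substrate) | C=C[C@]1(C(C)C)[C@]2(C)[C@@H](O[Si](C)(C)C(C)(C)C)C[C@@H](C)C[C@H](OCc3ccc(OC)cc3)[C@H]12 | intermediate
22 | cis-fused isopropylcyclopentene (Δ1(10), 8α-OPMB, 4β-OTBS) | C=1C[C@]2(C)[C@@H](O[Si](C)(C)C(C)(C)C)C[C@@H](C)C[C@H](OCc3ccc(OC)cc3)[C@@H]2C=1C(C)C | intermediate
23 | 1β,10β-diol | O[C@H]1C[C@]2(C)[C@@H](O[Si](C)(C)C(C)(C)C)C[C@@H](C)C[C@H](OCc3ccc(OC)cc3)[C@@H]2[C@]1(O)C(C)C | intermediate
24 | 1β-acetate | CC(=O)O[C@H]1C[C@]2(C)[C@@H](O[Si](C)(C)C(C)(C)C)C[C@@H](C)C[C@H](OCc3ccc(OC)cc3)[C@@H]2[C@]1(O)C(C)C | intermediate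
25 | 8α-alcohol | CC(=O)O[C@H]1C[C@]2(C)[C@@H](O[Si](C)(C)C(C)(C)C)C[C@@H](C)C[C@H](O)[C@@H]2[C@]1(O)C(C)C | intermediate
26 | 8-ketone | CC(=O)O[C@H]1C[C@]2(C)[C@@H](O[Si](C)(C)C(C)(C)C)C[C@@H](C)CC(=O)[C@@H]2[C@]1(O)C(C)C | intermediate
27 | bis-silyl compound (10β-OTMS, Δ7 silyl enol ether) | CC(=O)O[C@H]1C[C@]2(C)[C@@H](O[Si](C)(C)C(C)(C)C)C[C@@H](C)C=C(O[Si](C)(C)C)[C@@H]2[C@]1(O[Si](C)(C)C)C(C)C | intermediate
28 | Δ6-8-enone (10β-OTMS) | CC(=O)O[C@H]1C[C@]2(C)[C@@H](O[Si](C)(C)C(C)(C)C)CC(C)=CC(=O)[C@@H]2[C@]1(O[Si](C)(C)C)C(C)C | intermediate
29 | 8α-allylic alcohol (10β-OTMS) | CC(=O)O[C@H]1C[C@]2(C)[C@@H](O[Si](C)(C)C(C)(C)C)CC(C)=C[C@H](O)[C@@H]2[C@]1(O[Si](C)(C)C)C(C)C | intermediate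
30 | 4-hydroxybenzoic acid | OC(=O)c1ccc(O)cc1 | starting material
31 | tert-butyldimethylsilyl 4-[(tert-butyldimethylsilyl)oxy]benzoate | CC(C)(C)[Si](C)(C)OC(=O)c1ccc(O[Si](C)(C)C(C)(C)C)cc1 | intermediate (not isolated)
32 | 4-[(tert-butyldimethylsilyl)oxy]benzoic acid | CC(C)(C)[Si](C)(C)Oc1ccc(cc1)C(=O)O | intermediate
33 | protected ester | CC(=O)O[C@H]1C[C@]2(C)[C@@H](O[Si](C)(C)C(C)(C)C)CC(C)=C[C@H](OC(=O)c3ccc(O[Si](C)(C)C(C)(C)C)cc3)[C@@H]2[C@]1(O[Si](C)(C)C)C(C)C | intermediate
34 | CNP0146780.2 | CC(=O)O[C@H]1C[C@]2(C)[C@@H](O)CC(C)=C[C@H](OC(=O)c3ccc(O)cc3)[C@@H]2[C@]1(O)C(C)C | target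

## Step count and least certain steps

Total: 27 steps. Longest linear sequence: 26 steps (steps 1–24, 26, 27, from 1 to 34); step 25 is a one-step branch.

**Step 17 (key step).** Nickel may insert into the C9–C10 bond instead of C3–C10, since a nickel–carbon bond to the less substituted C9 is intrinsically easier to form, and ring closure would then occur at C9. An alkylnickel with a syn β-oxygen may also lose the C8 alkoxide, or the tetrasubstituted cyclopropane may fail to turn over.

**Step 8.** Neither alkene of 10 is a good initiation site (one electron-poor, one hindered), so oligomerisation through the vinyl ketone and catalyst decay may outrun ring closure. Fallback, closing the ring at the alcohol oxidation level: ester 7 is reduced with iBu2AlH at −78 °C to the aldehyde F1. Vinylmagnesium bromide 9 gives the dienol F2 as a mixture at the new carbinol. Ring-closing metathesis with the second-generation Grubbs catalyst, which now initiates at the unhindered allylic alcohol, gives the cycloheptenol F3 as C8 epimers. MnO2 oxidation converges both epimers on enone 11.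

**Step 22 (with step 23).** Enol silylation may occur partly towards C9, with epimerisation of the ring fusion on hydrolysis, or the β-silyloxy ketone may fragment by a retro-aldol path under the silyl triflate. Fallback without any enol derivative: ketone 26 is dehydrogenated directly with IBX in DMSO at 60–70 °C, where only C6–C7 can be desaturated because C9 has no β-hydrogen, to give the hydroxy enone F7. Silylation of its tertiary hydroxyl with TMSOTf and 2,6-lutidine returns to 28.

**Step 12.** The ylide may act as a base on the methyl ketone or trigger retro-Claisen cleavage of the non-enolisable 1,3-dicarbonyl unit, and the ketone is hindered. Fallback by addition and elimination: MeMgBr with CeCl3 in THF at −78 °C adds to the ketone of 16 in preference to the lactone and gives the tertiary alcohol F6. Syn-elimination with the Burgess reagent in warm benzene gives 17; the ionic pathway is disfavoured because the cation would sit next to the lactone carbonyl.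

**Step 9.** The catalyst and the resident C4/C6 centres may be mismatched, leading to poor facial selectivity at C8. Fallback by substrate control and inversion: NaBH4 with CeCl3·7H2O in MeOH reduces 11; if the 1R epimer F4 predominates, Mitsunobu reaction with 4-nitrobenzoic acid, PPh3 and diisopropyl azodicarboxylate gives the inverted 4-nitrobenzoate F5, and K2CO3 in MeOH releases 12.

## Further compounds

F1 | step 8 | (3R,5S)-5-[(tert-butyldimethylsilyl)oxy]-3,6-dimethylhept-6-enal | C=C(C)[C@@H](O[Si](C)(C)C(C)(C)C)C[C@@H](C)CC=O
F2 | step 8 | dienol, the C3 carbinol epimers corresponding to ketone 10 | C=C(C)[C@@H](O[Si](C)(C)C(C)(C)C)C[C@@H](C)CC(O)C=C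
F3 | step 8 | (4S,6S)-4-[(tert-butyldimethylsilyl)oxy]-3,6-dimethylcyclohept-2-en-1-ol, C1 epimers | OC1C=C(C)[C@@H](O[Si](C)(C)C(C)(C)C)C[C@@H](C)C1
F4 | step 9 | (1R,4S,6S)-4-[(tert-butyldimethylsilyl)oxy]-3,6-dimethylcyclohept-2-en-1-ol | O[C@H]1C=C(C)[C@@H](O[Si](C)(C)C(C)(C)C)C[C@@H](C)C1
F5 | step 9 | (1S,4S,6S)-4-[(tert-butyldimethylsilyl)oxy]-3,6-dimethylcyclohept-2-en-1-yl 4-nitrobenzoate | O=C(O[C@@H]1C=C(C)[C@@H](O[Si](C)(C)C(C)(C)C)C[C@@H](C)C1)c1ccc(cc1)[N+](=O)[O-]
F6 | step 12 | hydroxyisopropyl lactone (as 16, exo 2-hydroxyprop-2-yl on C10) | CC(C)(O)[C@@]12C(=O)O[C@H]3C[C@H](C)C[C@H](O[Si](C)(C)C(C)(C)C)[C@]1(C)[C@@H]23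
F7 | step 22 | hydroxy enone (Δ6-8-enone with free 10β-OH) | CC(=O)O[C@H]1C[C@]2(C)[C@@H](O[Si](C)(C)C(C)(C)C)CC(C)=CC(=O)[C@@H]2[C@]1(O)C(C)C
A1 | alternative 1 | formyl cyclopentane with methallyl ketone side chain (ene substrate) | CC1(C)O[C@H]2C[C@](C)(C=O)[C@H](C(=O)CC(C)=C)[C@]2(O1)C(C)C
A2 | alternative 1 | 4-hydroxy-6-methylene hydroazulen-8-one acetonide | CC1(C)O[C@H]2C[C@]3(C)[C@@H](O)CC(=C)CC(=O)[C@@H]3[C@]2(O1)C(C)C
A3 | alternative 2 | trans-decalin hydroxy mesylate (C8 tertiary OH, C9 equatorial mesylate) | C1C[C@]2(C)[C@@H](O[Si](C)(C)C(C)(C)C)C[C@@H](C)C[C@@]2(O)[C@H](OS(C)(=O)=O)[C@H]1O[Si](CC)(CC)CC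
A4 | alternative 2 | cis-fused hydroazulen-8-one | C1C[C@]2(C)[C@@H](O[Si](C)(C)C(C)(C)C)C[C@@H](C)CC(=O)[C@@H]2[C@H]1O[Si](CC)(CC)CC
A5 | alternative 3 | tertiary α-chloro ketone tethered to a 2-silyloxy diene through the acetonide | CC1(C)O[C@@H](CC(C)(Cl)C(C)=O)[C@@](O1)(C(C)C)/C=C(O[Si](C)(C)C(C)(C)C)/C=C/C
A6 | alternative 3 | hydroazulen-4-one with C7–C8 silyl enol ether | CC1(C)O[C@H]2C[C@]3(C)C(=O)C[C@H](C)C=C(O[Si](C)(C)C(C)(C)C)[C@@H]3[C@]2(O1)C(C)C
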